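**Retrosynthetic overview**
1. The CH2 bridge is cut last: ring B (the cyclohexadienone ring, as acetylfilicinic acid 14) is joined to ring A (butanoylphloroglucinol 17, from phloroglucinol by Friedel–Crafts acylation) through a Mannich base and its 6-methylene trione.
2. 14 comes from the fully masked dienone 13 (silyl enol ether, ethyl enol ether, dioxolane) in a single acid hydrolysis.
3. 13 comes from cyclobutenone 4 and the masked-acetyl siloxyalkyne 9 by a thermal pericyclic cascade (4π opening, [2+2], 4π opening, 6π closure); the last event closes ring B between the quaternary CMe2 carbon (C4) and the oxygenated carbon next to the acetyl-bearing carbon (C3).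
4. Enabling feature: ring B carries oxygen on C1, C3 and C5 and a quaternary C4 with two methyl groups. The alternating oxygens are one ketene carbonyl plus two ynol-ether oxygens, and C4, having no hydrogen, stops the 6π product at the dienone level instead of letting it become a phenol.
5. Ring order: four-membered ring of 4, then the transient four-membered ring of 11, then six-membered ring B; ring A is bought.

Key step: step 4

Remark: the target is a β-triketone that exists as rapidly equilibrating enol tautomers and has no stereocentre; the given SMILES is taken as one tautomer of the compound the route aims at.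

**Step 1**
Reactants: 1 isobutyryl chloride; 2 ethoxyacetylene
Product: 4 3-ethoxy-4,4-dimethylcyclobut-2-en-1-one, via dimethylketene 3 (not isolated)
Conditions: Et3N, 2 (excess), Et2O, 0 °C to rt
Reagents that add atoms: none
Why: Dehydrochlorination should give dimethylketene, which undergoes the known regioselective ketene–ynol ether [2+2] cycloaddition (ketene carbonyl carbon to the unsubstituted alkyne carbon) to the 3-alkoxycyclobutenone.

**Step 2**
Reactants: 5 but-3-yn-2-one
Product: 6 2-ethynyl-2-methyl-1,3-dioxolane
Conditions: Me3SiOCH2CH2OSiMe3, Me3SiOTf (cat.), CH2Cl2, −78 °C to −20 °C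
Reagents that add atoms: 1,2-bis(trimethylsiloxy)ethane, C[Si](C)(C)OCCO[Si](C)(C)C
Why: Noyori acetalization at low temperature should ketalize the carbonyl without conjugate addition to the ynone, driven by formation of the strong Si–O–Si bond.

**Step 3**
Reactants: 6 2-ethynyl-2-methyl-1,3-dioxolane
Product: 9 2-methyl-2-({[tri(propan-2-yl)silyl]oxy}ethynyl)-1,3-dioxolane, via lithium acetylide 7 (not isolated), via lithium ynolate 8 (not isolated)
Conditions: n-BuLi, THF, −78 °C; t-BuOOLi (from t-BuOOH + LiN(SiMe3)2), −78 to 0 °C; TIPSOTf, −78 °C to rt
Reagents that add atoms: lithium tert-butyl peroxide, [Li+].[O-]OC(C)(C)C; triisopropylsilyl trifluoromethanesulfonate, CC(C)[Si](OS(=O)(=O)C(F)(F)F)(C(C)C)C(C)C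
Why: Electrophilic oxygen transfer from the lithium peroxide to the lithium acetylide (acetylide oxidation to an ynolate) followed by O-silylation with the bulky silyl triflate is the established route from terminal alkynes to isolable triisopropylsiloxyalkynes.

**Step 4**
Reactants: 4 3-ethoxy-4,4-dimethylcyclobut-2-en-1-one; 9 2-methyl-2-({[tri(propan-2-yl)silyl]oxy}ethynyl)-1,3-dioxolane
Product: 13 5-ethoxy-6,6-dimethyl-2-(2-methyl-1,3-dioxolan-2-yl)-3-{[tri(propan-2-yl)silyl]oxy}cyclohexa-2,4-dien-1-one, via vinylketene 10 (not isolated), via 4-vinylcyclobutenone 11 (not isolated), via dienylketene 12 (not isolated)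
Conditions: 4 (1.5 equiv), toluene, sealed tube, 110 °C, dark
Reagents that add atoms: none
Why: Heating should open 4 by conrotatory 4π electrocyclic ring opening to vinylketene 10, which the siloxyalkyne intercepts in a regioselective [2+2] cycloaddition to give 11; a second, reversible 4π opening gives dienylketene 12, and thermal disrotatory 6π electrocyclization between the ketene carbon and the dimethyl-substituted diene terminus closes the six-membered carbocycle. The closest known reaction type is the Danheiser benzannulation of cyclobutenones with siloxyalkynes, in the variant where a 4,4-disubstituted cyclobutenone delivers a 6,6-disubstituted cyclohexa-2,4-dienone instead of a phenol. Ring B is closed in the 6π electrocyclic mode, and no stereocentre is created because the product is achiral (the one stereocentre of transient 11 is destroyed on ring opening). The step needs the [2+2] regiochemistry in which the ketene carbonyl carbon bonds to the alkyne carbon that carries the dioxolane; the oxygen-polarised triple bond secures this (nucleophilic β-carbon to electrophilic ketene carbon), so the silyloxy carbon ends up between the masked-acetyl carbon and the ring CH. It also needs the ketene carbon and the ethoxy-isobutenyl group cis on the central double bond of 12, which the reversibility of the ring opening secures, since the isomer that cannot close returns to 11. The two methyl groups on the closing terminus leave no hydrogen for tautomerisation, so the product stays at the dienone oxidation level the target requires.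

**Step 5**
Reactants: 13 5-ethoxy-6,6-dimethyl-2-(2-methyl-1,3-dioxolan-2-yl)-3-{[tri(propan-2-yl)silyl]oxy}cyclohexa-2,4-dien-1-one
Product: 14 2-acetyl-3,5-dihydroxy-4,4-dimethylcyclohexa-2,5-dien-1-one (acetylfilicinic acid)
Conditions: 2 M aq. HCl, THF, 50 °C
Reagents that add atoms: water, O
Why: Acid hydrolysis should cleave the silyl enol ether, the vinylogous ethyl ester and the dioxolane in one operation, all three being acid-labile, while the resulting enolised β-triketone is stable to dilute acid.

**Step 6**
Reactants: 15 phloroglucinol; 16 butanoyl chloride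
Product: 17 1-(2,4,6-trihydroxyphenyl)butan-1-one
Conditions: AlCl3 (3 equiv), PhNO2, rt to 60 °C; aq. HCl work-up
Reagents that add atoms: none
Why: Friedel–Crafts acylation of the electron-rich triphenol should stop at the mono-ketone because the first acyl group, chelated to aluminium, deactivates the ring.

**Step 7**
Reactants: 14 2-acetyl-3,5-dihydroxy-4,4-dimethylcyclohexa-2,5-dien-1-one; 17 1-(2,4,6-trihydroxyphenyl)butan-1-one
Product: 20 2-acetyl-6-[(3-butanoyl-2,4,6-trihydroxyphenyl)methyl]-3,5-dihydroxy-4,4-dimethylcyclohexa-2,5-dien-1-one (target), via Mannich base 18 (not isolated), via enetrione 19 (not isolated)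
Conditions: [Me2N=CH2]I (1.05 equiv), MeCN, rt; then 17 (3 equiv), 70 °C
Reagents that add atoms: N,N-dimethylmethylideneammonium iodide (Eschenmoser's salt), C[N+](C)=C.[I-]
Why: A Mannich reaction with the preformed iminium ion should functionalise C6, the only unsubstituted ring carbon of 14; thermal retro-Michael loss of dimethylamine then gives the 6-methylene trione, which is captured in a Friedel–Crafts-type conjugate addition by the free ring position of 17, used in excess to hold back double alkylation.

**Compound list**
1 | isobutyryl chloride (2-methylpropanoyl chloride) | CC(C)C(=O)Cl | starting material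
2 | ethoxyacetylene (ethoxyethyne) | CCOC#C | starting material
3 | dimethylketene | CC(C)=C=O | intermediate
4 | 3-ethoxy-4,4-dimethylcyclobut-2-en-1-one | CCOC1=CC(=O)C1(C)C | intermediate
5 | but-3-yn-2-one | CC(=O)C#C | starting material
6 | 2-ethynyl-2-methyl-1,3-dioxolane | CC1(C#C)OCCO1 | intermediate
7 | lithium acetylide of 6, [(2-methyl-1,3-dioxolan-2-yl)ethynyl]lithium | [Li]C#CC1(C)OCCO1 | intermediate
8 | lithium 2-(2-methyl-1,3-dioxolan-2-yl)ethyn-1-olate (lithium ynolate) | [Li+].[O-]C#CC1(C)OCCO1 | intermediate
9 | 2-methyl-2-({[tri(propan-2-yl)silyl]oxy}ethynyl)-1,3-dioxolane | CC1(C#CO[Si](C(C)C)(C(C)C)C(C)C)OCCO1 | intermediate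
10 | 3-ethoxy-4-methylpenta-1,3-dien-1-one (vinylketene) | O=C=CC(OCC)=C(C)C | intermediate
11 | 4-(1-ethoxy-2-methylprop-1-en-1-yl)-2-(2-methyl-1,3-dioxolan-2-yl)-3-{[tri(propan-2-yl)silyl]oxy}cyclobut-2-en-1-one (racemic, transient) | CCOC(=C(C)C)C1C(=O)C(C2(C)OCCO2)=C1O[Si](C(C)C)(C(C)C)C(C)C | intermediate
12 | (3E)-5-ethoxy-6-methyl-2-(2-methyl-1,3-dioxolan-2-yl)-3-{[tri(propan-2-yl)silyl]oxy}hepta-1,3,5-trien-1-one (dienylketene; ketene carbon and C5 cis) | O=C=C(C1(C)OCCO1)/C(O[Si](C(C)C)(C(C)C)C(C)C)=C\C(OCC)=C(C)C | intermediate
13 | 5-ethoxy-6,6-dimethyl-2-(2-methyl-1,3-dioxolan-2-yl)-3-{[tri(propan-2-yl)silyl]oxy}cyclohexa-2,4-dien-1-one | CCOC1=CC(O[Si](C(C)C)(C(C)C)C(C)C)=C(C2(C)OCCO2)C(=O)C1(C)C | intermediate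
14 | 2-acetyl-3,5-dihydroxy-4,4-dimethylcyclohexa-2,5-dien-1-one (acetylfilicinic acid) | CC(=O)C1=C(O)C(C)(C)C(O)=CC1=O | intermediate
15 | phloroglucinol (benzene-1,3,5-triol) | Oc1cc(O)cc(O)c1 | starting material
16 | butanoyl chloride | CCCC(=O)Cl | starting material
17 | 1-(2,4,6-trihydroxyphenyl)butan-1-one | CCCC(=O)c1c(O)cc(O)cc1O | intermediate
18 | 2-acetyl-6-[(dimethylamino)methyl]-3,5-dihydroxy-4,4-dimethylcyclohexa-2,5-dien-1-one (Mannich base, present as its hydroiodide) | CC(=O)C1=C(O)C(C)(C)C(O)=C(CN(C)C)C1=O | intermediate
19 | 2-acetyl-3-hydroxy-4,4-dimethyl-6-methylidenecyclohex-2-ene-1,5-dione (enetrione) | CC(=O)C1=C(O)C(C)(C)C(=O)C(=C)C1=O | intermediate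
20 | 2-acetyl-6-[(3-butanoyl-2,4,6-trihydroxyphenyl)methyl]-3,5-dihydroxy-4,4-dimethylcyclohexa-2,5-dien-1-one | CCCC(=O)c1c(O)cc(O)c(CC2=C(O)C(C)(C)C(O)=C(C(C)=O)C2=O)c1O | target

**Step count and risks**
Total steps: 7. Longest linear sequence: 5 steps (steps 2, 3, 4, 5, 7).

The step most likely to fail is step 4. The [2+2] capture of vinylketene 10 by the hindered, inductively deactivated siloxyalkyne may be too slow, so that 1,5-hydrogen shift of the vinylketene or its oligomerisation consumes the material. The fallback sets out from 4 and replaces the alkyne partner by unhindered ethoxyacetylene 2, used in excess in toluene at 90 °C in a sealed tube. The same pericyclic cascade should then give 3,5-diethoxy-6,6-dimethylcyclohexa-2,4-dien-1-one F1. Aqueous HCl in THF should hydrolyse both vinylogous ester groups to 3,5-dihydroxy-6,6-dimethylcyclohexa-2,4-dien-1-one (filicinic acid) F2. C-acetylation by O-acylation and acyl migration (AcOH, DCC, DMAP, CH2Cl2) should then deliver 14, where the route is rejoined. The two free ring carbons of F2 are equivalent, so only over-acylation has to be held back by stoichiometry.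

The second is step 7. Cross-selectivity may be lost through transfer of the methylene unit between molecules of the filicinic partner, giving a symmetrical methylene-bridged dimer, or through a second alkylation of the phloroglucinol ring. The fallback reverses the roles of the partners and sets out from 17. Treatment with [Me2N=CH2]I (1 equiv, MeCN, rt, NaHCO3 work-up) should give 1-{3-[(dimethylamino)methyl]-2,4,6-trihydroxyphenyl}butan-1-one F3. Heating F3 with 14 in 1,4-dioxane at 100 °C should expel dimethylamine to an ortho-quinone methide, which is captured by C6 of 14, the single nucleophilic carbon of that partner, to come back to the route at 20. In this order no electrophilic methylene derivative of 14 exists, so its symmetrical dimer cannot form.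

The third is step 3. Oxygen transfer to the acetylide may be incomplete, or the ynolate may be silylated on carbon to a silylketene. The fallback sets out from 6 and reaches the ynolate by polarity reversal at the alkyne instead of acetylide oxidation. PhI(OH)OTs (CHCl3, reflux, desiccant) should convert 6 into [(2-methyl-1,3-dioxolan-2-yl)ethynyl](phenyl)iodonium 4-methylbenzenesulfonate F4. Catalytic CuOTf in MeCN should collapse F4, with loss of iodobenzene, to (2-methyl-1,3-dioxolan-2-yl)ethynyl 4-methylbenzenesulfonate F5. MeLi (THF, −78 °C) attacks F5 at sulfur and releases ynolate 8, which TIPSCl should silylate on oxygen to 9, where the route is rejoined.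

**Further compounds**
F1 | step 4 | 3,5-diethoxy-6,6-dimethylcyclohexa-2,4-dien-1-one | O=C1C=C(OCC)C=C(OCC)C1(C)C
F2 | step 4 | 3,5-dihydroxy-6,6-dimethylcyclohexa-2,4-dien-1-one (filicinic acid) | O=C1C=C(O)C=C(O)C1(C)C
F3 | step 7 | 1-{3-[(dimethylamino)methyl]-2,4,6-trihydroxyphenyl}butan-1-one | CCCC(=O)c1c(O)cc(O)c(CN(C)C)c1O
F4 | step 3 | [(2-methyl-1,3-dioxolan-2-yl)ethynyl](phenyl)iodonium 4-methylbenzenesulfonate | CC1(C#C[I+]c2ccccc2)OCCO1.Cc1ccc(cc1)S(=O)(=O)[O-]
F5 | step 3 | (2-methyl-1,3-dioxolan-2-yl)ethynyl 4-methylbenzenesulfonate | CC1(C#COS(=O)(=O)c2ccc(C)cc2)OCCO1
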